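Numbering: the tricycle is numbered as a fluorene (ring C = C1–C4, C4a, C9a; ring B = C4a, C4b, C8a, C9, C9a; ring A = C4b, C5–C8, C8a); lactam atoms are primed (N1', C2'–C5').
Retrosynthetic cuts, in order: the C5'–OH bond and the C3'=C4' unsaturation; the aryl–O bond at C9, which opens the 13-membered paracyclophane; the C3'–C(=O) bond to the C1 arm; the C4a–C4b bond of ring B; both bonds of the C9 carbonyl carbon (to C8a and C9a).
Enabling feature: ring B is a cyclopentane held between cyclohexane ring A and cyclohexene ring C, and its oxygen-bearing C9 sits between the fusion carbons C8a and C9a. At the C4a–C4b bond the methyl on quaternary C4b and the C4a–C4 bond of ring C share one face, which is what conrotatory 4π closure of a (ring A cyclohexenyl)(ring C cyclohexadienyl) ketone delivers.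
Forward order: ring A (enol triflate) and ring C (dienylstannane) are made separately and joined through CO. Ring B is closed by a reductive Nazarov cyclisation, the lactam is added by aldol/oxidation, and the macrocycle is closed by Ullmann etherification. The lactam is then dehydrogenated and hydroxylated.
Stereochemistry: C6/C8 come from chiral lithium amide desymmetrisation of a meso ketone, and C1/C2 from a copper–bis(oxazoline) Diels–Alder reaction. C4a/C4b/C8a/C9a come from the electrocyclisation and its reductive termination under control of those four centres, and C9 from convex-face hydride. C5' comes from L-4-iodophenylalanine and is held by the macrocycle on hydroxylation.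

Key step: step 15

Face convention: β is the face of H-4a. "Core configuration" means H-4a, H-8a, H-9a, 6-Me, 8-Me and the C1 arm β; 4b-Me and the 2-vinyl group α; from step 16 on, the oxygen at C9 is α (H-9 β).
Assumption 1: the sense of deprotonation by the chiral lithium amide is taken by analogy with 4-substituted and cis-2,6-dialkyl cyclohexanones; if it proved opposite, the equally available (R,R)-amine would be used.
Assumption 2: the facial sense of the copper–bis(oxazoline) catalyst is taken from the acryloyl-oxazolidinone benchmark ((S,S)-ligand: attack on the Cα Re face), hence the (R,R)-ligand here.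
Assumption 3: the C5' hemiaminal is configurationally labile (ring–chain tautomerism), and the natural epimer is taken to be the more stable one inside the macrocycle.

Step 1
Reactants: 1 2,4,6-trimethylphenol
Product: 2 2,4,6-trimethylcyclohexan-1-ol (stereoisomer mixture; mainly all-cis)
Conditions: H2 (60 bar), 5% Rh/Al2O3, i-PrOH, 60 °C
Reagents that add atoms: none
Why: Heterogeneous arene hydrogenation over rhodium saturates alkylphenols with little hydrogenolysis, and the isomer mixture is harmless because step 2 equilibrates both α-carbons against C4.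

Step 2
Reactants: 2 2,4,6-trimethylcyclohexan-1-ol
Product: 3 all-cis-2,4,6-trimethylcyclohexan-1-one (meso)
Conditions: NaOCl (aq), AcOH, 0 °C to rt; then NaOMe (cat.), MeOH, rt
Reagents that add atoms: none
Why: Hypochlorite oxidation of the secondary alcohol followed by base equilibration of both α-carbons should converge on the meso ketone with all three methyl groups equatorial.

Step 3
Reactants: 3 all-cis-2,4,6-trimethylcyclohexan-1-one
Product: 5 (4R,6S)-2,4,6-trimethylcyclohex-1-en-1-yl trifluoromethanesulfonate, via lithium enolate 4 (not isolated)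
Conditions: (S,S)-bis(1-phenylethyl)amine, n-BuLi, LiCl, THF, −78 °C; then N-(5-chloro-2-pyridyl)triflimide, −78 to 0 °C
Reagents that add atoms: N-(5-chloropyridin-2-yl)-1,1,1-trifluoro-N-(trifluoromethylsulfonyl)methanesulfonamide O=S(=O)(N(c1ccc(Cl)cn1)S(=O)(=O)C(F)(F)F)C(F)(F)F
Why: Enantioselective deprotonation by a C2-symmetric chiral lithium amide removes one of the two enantiotopic axial α-hydrogens of the meso ketone, which makes C4 and C6 (later C6 and C8 of the core) stereogenic, O-sulfonylation of the tetrasubstituted enolate fixes the alkene position, and any minor enantiomer becomes a separable diastereomer after step 14.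

Step 4
Reactants: 6 3-methylbut-2-enal
Product: 7 (1E)-3-methylbuta-1,3-dien-1-yl acetate
Conditions: isopropenyl acetate, p-TsOH (cat.), reflux, acetone distilled off
Reagents that add atoms: isopropenyl acetate CC(=C)OC(C)=O
Why: Acid-catalysed enol-acetate exchange through the extended enol of the enal gives the 1-acetoxy diene, with the E isomer favoured and the one that reaches the s-cis geometry easily.

Step 5
Reactants: 8 1,3-oxazolidin-2-one; 9 ethyl (2E)-4-chloro-4-oxobut-2-enoate
Product: 10 ethyl (2E)-4-oxo-4-(2-oxo-1,3-oxazolidin-3-yl)but-2-enoate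
Conditions: Et3N, DMAP (cat.), CH2Cl2, 0 °C
Reagents that add atoms: none
Why: N-Acylation of the oxazolidinone by the acid chloride gives a doubly activated fumaric dienophile in which only the imide end can chelate the catalyst.

Step 6
Reactants: 7 (1E)-3-methylbuta-1,3-dien-1-yl acetate; 10 ethyl (2E)-4-oxo-4-(2-oxo-1,3-oxazolidin-3-yl)but-2-enoate
Product: 11 ethyl (1S,6R)-5-acetoxy-3-methyl-6-(2-oxo-1,3-oxazolidine-3-carbonyl)cyclohex-3-ene-1-carboxylate (C5 epimers)
Conditions: Cu(SbF6)2·(R,R)-t-Bu-box (10 mol %; from CuCl2, AgSbF6 and 2,2'-(propane-2,2-diyl)bis[(4R)-4-tert-butyl-4,5-dihydro-1,3-oxazole]), CH2Cl2, −20 °C to rt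
Reagents that add atoms: none
Why: In this catalytic asymmetric Diels–Alder reaction the square-planar divalent copper chelate of the s-cis imide exposes one alkene face (sets C6 and, through the E alkene, the trans C1), the chelated carbonyl places the acetoxy carbon next to the imide carbon and para to the methyl group, the acetoxy centre is erased later, and a fumarate is chosen over a pentadienoate because the latter could also react at its terminal alkene.

Step 7
Reactants: 11 Diels–Alder adduct
Product: 12 ethyl (1S,6S)-5-acetoxy-6-(hydroxymethyl)-3-methylcyclohex-3-ene-1-carboxylate (C5 epimers)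
Conditions: NaBH4, THF/H2O (4:1), 0 °C to rt
Reagents that add atoms: none
Why: Borohydride reduction of the activated N-acyl oxazolidinone to the primary alcohol proceeds under conditions that leave simple esters alone, so the two carbonyl arms are told apart without touching a stereocentre.

Step 8
Reactants: 12 hydroxy ester
Product: 13 (3aS,7aS)-6-methyl-1,3,3a,4,7,7a-hexahydro-2-benzofuran-1,4-diol (trans-fused lactol; C1 and C4 epimers)
Conditions: i-Bu2AlH (4.5 equiv), CH2Cl2, −78 °C; Rochelle salt work-up
Reagents that add atoms: none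
Why: Partial ester reduction at low temperature stops at the aluminium hemiacetal, which ends as the trans-fused lactol with the neighbouring hydroxymethyl group, and the acetate is cleaved in the same operation.

Step 9
Reactants: 13 lactol
Product: 14 (5R,6S)-5-ethenyl-6-(hydroxymethyl)-3-methylcyclohex-2-en-1-ol (C1 epimers)
Conditions: Ph3PCH3Br, KOt-Bu, THF, 0 °C to rt
Reagents that add atoms: methyltriphenylphosphonium bromide C[P+](c1ccccc1)(c1ccccc1)c1ccccc1.[Br-]
Why: Wittig methylenation of the lactol through its open hydroxy aldehyde installs the vinyl group and frees the primary alcohol, and the aldehyde α-carbon is safe because it already holds the more stable trans arrangement.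

Step 10
Reactants: 14 diol
Product: 15 [(1S,6R)-6-ethenyl-2-hydroxy-4-methylcyclohex-3-en-1-yl]methyl 2,2-dimethylpropanoate (C2 epimers)
Conditions: PivCl (1.05 equiv), pyridine, CH2Cl2, 0 °C
Reagents that add atoms: pivaloyl chloride CC(C)(C)C(=O)Cl
Why: In this sterically controlled acylation the bulky acid chloride should take the primary alcohol well before the secondary allylic one.

Step 11
Reactants: 15 hydroxy pivalate
Product: 16 [(1S,6R)-6-ethenyl-4-methyl-2-oxocyclohex-3-en-1-yl]methyl 2,2-dimethylpropanoate
Conditions: MnO2 (activated), CH2Cl2, rt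
Reagents that add atoms: none
Why: Allylic alcohol oxidation under neutral heterogeneous conditions converges both carbinol epimers on one enone and avoids base-induced β-elimination of pivalate.

Step 12
Reactants: 16 enone
Product: 17 [(1S,6S)-6-ethenyl-4-methyl-2-(trifluoromethylsulfonyloxy)cyclohexa-2,4-dien-1-yl]methyl 2,2-dimethylpropanoate
Conditions: Tf2O, 2,6-di-tert-butyl-4-methylpyridine, CH2Cl2, 0 °C to rt
Reagents that add atoms: trifluoromethanesulfonic anhydride O=S(=O)(OS(=O)(=O)C(F)(F)F)C(F)(F)F
Why: O-Sulfonylation of the enone gives a delocalised allyl cation from which the very hindered pyridine should remove the accessible, axially aligned γ-hydrogen at C5 rather than the tertiary α'-hydrogen at C1 flanked by two branches, as in the known through-conjugated dienyl triflate formation from cyclic enones such as steroidal 4-en-3-ones, while the non-basic medium excludes pivalate elimination and leaves both stereocentres untouched.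

Step 13
Reactants: 17 dienyl triflate
Product: 18 [(1S,6S)-6-ethenyl-4-methyl-2-(trimethylstannyl)cyclohexa-2,4-dien-1-yl]methyl 2,2-dimethylpropanoate
Conditions: Me3SnSnMe3, Pd(PPh3)4 (5 mol %), LiCl, THF, 60 °C
Reagents that add atoms: hexamethylditin C[Sn](C)(C)[Sn](C)(C)C
Why: Palladium-catalysed triflate-to-tin exchange with a distannane (Stille-type stannylation), with chloride aiding turnover, keeps both alkene positions and both stereocentres.

Step 14
Reactants: 5 ring A enol triflate; 18 ring C dienylstannane
Product: 19 [(1R,6S)-6-ethenyl-4-methyl-2-[(4R,6S)-2,4,6-trimethylcyclohex-1-ene-1-carbonyl]cyclohexa-2,4-dien-1-yl]methyl 2,2-dimethylpropanoate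
Conditions: CO (1 atm), Pd2(dba)3 (2.5 mol %), AsPh3 (20 mol %), LiCl, NMP, 50 °C
Reagents that add atoms: carbon monoxide [C-]#[O+]
Why: In this carbonylative Stille coupling zerovalent palladium adds to triflate 5, CO inserts before the slow transmetalation of the hindered alkenylpalladium, and transfer of the dienyl group from 18 gives the cross-conjugated ketone, the classical entry to Nazarov substrates.

Step 15
Reactants: 19 cyclohexenyl cyclohexadienyl ketone
Product: 21 [(1R,2S,4aS,4bS,6R,8S,8aR,9aR)-2-ethenyl-4,4b,6,8-tetramethyl-9-oxo-2,4a,4b,5,6,7,8,8a,9,9a-decahydro-1H-fluoren-1-yl]methyl 2,2-dimethylpropanoate, via difluoroboron enolate 20 (not isolated)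
Conditions: BF3·OEt2 (2.5 equiv), Et3SiH (10 equiv), CH2Cl2, −78 to −20 °C; cold pH 7 buffer
Reagents that add atoms: none
Why: BF3 binds the ketone oxygen of 19 and turns the cross-conjugated system into a 3-oxidopentadienyl cation (C4b=C8a–C9–C9a=C4a, extended by the C3=C4 alkene) whose U shape is favoured because both α-carbons are ring carbons, and thermal 4π conrotatory electrocyclisation then joins C4a to C4b and closes the five-membered ring B as a pericyclic closure, not a polar 5-endo attack. Because the inward-pointing groups are the C4b methyl and H-4a, conrotation puts them on opposite faces, which fixes the cis relation between the C4b methyl and the C4a–C4 bond. Of the two rotation senses the required one lets ring A settle into a chair with the new C4b methyl axial and the 6- and 8-methyl groups equatorial (the other forces three syn-axial methyl groups), and it forms the new bond on the face of ring C opposite the adjacent C1 pivaloyloxymethyl arm, so both resident stereo-arrays favour the same rotation. Excess Et3SiH then gives hydride to the less congested terminus C9a of the 2-oxidoallyl cation from the convex face syn to H-4a (the other face is covered by the folded ring C and the C4b methyl), which sets the cis B/C fusion and leaves enolate 20. The cold buffered quench protonates C8a of 20 axially, anti to the axial C4b methyl, giving the kinetic trans A/B hydrindanone, so 21 is kept from acid and base and reduced at once. The closest known reaction type is the Lewis acid/trialkylsilane reductive (interrupted) Nazarov cyclisation of bis(cycloalkenyl) ketones, and the step needs closure to outrun direct ionic reduction and proton loss, which the pre-organised geometry, the low temperature and the large excess of silane are meant to secure.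

Step 16
Reactants: 21 tricyclic ketone pivalate
Product: 23 (1R,2S,4aS,4bS,6R,8S,8aR,9S,9aR)-2-ethenyl-1-(hydroxymethyl)-4,4b,6,8-tetramethyl-2,4a,4b,5,6,7,8,8a,9,9a-decahydro-1H-fluoren-9-ol, via hydroxy pivalate 22 (not isolated)
Conditions: LiAlH4, Et2O, −78 °C, then 0 °C
Reagents that add atoms: none
Why: Hydride reduction should attack C9 from the open β face (the α face is screened by the 4b-methyl group and the folded ring C), which sets the 9α-alcohol before any enolisation of the labile hydrindanone, and warming then cleaves the pivalate reductively.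

Step 17
Reactants: 23 diol
Product: 24 bis(triethylsilyl) ether of 23 (core configuration; 9α-OSiEt3)
Conditions: Et3SiOTf (2.5 equiv), 2,6-lutidine, CH2Cl2, 0 °C
Reagents that add atoms: triethylsilyl trifluoromethanesulfonate CC[Si](CC)(CC)OS(=O)(=O)C(F)(F)F
Why: A silyl triflate with a hindered pyridine base silylates both the primary and the congested secondary alcohol, setting up their differentiation in step 18.

Step 18
Reactants: 24 bis(triethylsilyl) ether
Product: 26 9α-(triethylsilyloxy) tricyclic 1-carbaldehyde (core configuration), via alkoxysulfonium chloride 25 (not isolated)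
Conditions: (COCl)2, DMSO, CH2Cl2, −78 to −40 °C; Et3N, −78 °C to rt
Reagents that add atoms: none
Why: Under Swern conditions the activated sulfoxide cleaves primary triethylsilyl ethers and oxidises them directly to aldehydes while a hindered secondary silyl ether survives, and C1 keeps its configuration because the formyl group is already trans to both neighbours.

Step 19
Reactants: 27 N-Boc-4-iodo-L-phenylalanine; 28 Meldrum's acid
Product: 30 tert-butyl N-[(2R)-1-(2,2-dimethyl-4,6-dioxo-1,3-dioxan-5-yl)-3-(4-iodophenyl)propan-2-yl]carbamate, via acyl Meldrum's acid 29 (not isolated)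
Conditions: EDC·HCl, DMAP, CH2Cl2, 0 °C to rt; aq. KHSO4 wash; then AcOH, NaBH4, 0 °C to rt
Reagents that add atoms: none
Why: Carbodiimide C-acylation of Meldrum's acid followed by borohydride/acetic acid deoxygenation of the enolised ketone extends the amino acid chain without touching its stereocentre.

Step 20
Reactants: 30 alkyl Meldrum's acid
Product: 31 tert-butyl (2R)-2-(4-iodobenzyl)-5-oxopyrrolidine-1-carboxylate
Conditions: toluene, 110 °C
Reagents that add atoms: none
Why: Thermal opening of the Meldrum's acid unit, capture by the carbamate nitrogen and decarboxylation (decarboxylative lactamisation) give the N-Boc γ-lactam with the stereocentre intact.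

Step 21
Reactants: 31 N-Boc lactam; 26 aldehyde
Product: 33 aldol adduct: N-Boc (5'R)-5'-(4-iodobenzyl)-2'-oxopyrrolidin-3'-yl carbinol at the C1 arm (9α-OSiEt3; carbinol and C3' epimers), via lactam lithium enolate 32 (not isolated)
Conditions: LiN(SiMe3)2, THF, −78 °C; then 26, −78 °C
Reagents that add atoms: none
Why: Aldol addition of the N-Boc lactam lithium enolate to the aldehyde forms the C3'–C bond fast enough at −78 °C to spare C1, and the two new centres may form as mixtures because one is oxidised in step 22 and the other becomes sp2 in step 25.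

Step 22
Reactants: 33 aldol adduct
Product: 34 β-keto lactam: N-Boc (5'R)-3'-(core-1-carbonyl)-5'-(4-iodobenzyl)pyrrolidin-2'-one (9α-OSiEt3; C3' labile)
Conditions: Dess–Martin periodinane, NaHCO3, CH2Cl2, rt
Reagents that add atoms: none
Why: Dess–Martin oxidation under buffered neutral conditions converges the aldol diastereomers on one β-keto lactam.

Step 23
Reactants: 34 silyl-protected β-keto lactam
Product: 35 9α-hydroxy β-keto lactam (core configuration; C3' labile)
Conditions: HF·pyridine, pyridine, THF, 0 °C
Reagents that add atoms: none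
Why: Buffered fluoride desilylation frees the 9α-alcohol without harming the Boc group or C1, and any five-membered hemiketal form reopens under the basic conditions of step 24.

Step 24
Reactants: 35 9α-hydroxy β-keto lactam
Product: 36 N-Boc 13-membered paracyclophane β-keto lactam (target skeleton with C3'-H; C4'-H2; C5'-H)
Conditions: CuI (1 equiv), 3,4,7,8-tetramethyl-1,10-phenanthroline, Cs2CO3, 4 Å MS, toluene (1 mM), 110 °C
Reagents that add atoms: none
Why: Copper-mediated Ullmann-type O-arylation of a secondary alcohol by an aryl iodide, run intramolecularly at high dilution, forms the C9–O–aryl bond with retention at C9 and closes the macrocycle, while the β-keto lactam sits as its caesium enolate (shielded from retro-Claisen attack) and the para geometry rules out internal C- or N-arylation.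

Step 25
Reactants: 36 macrocyclic β-keto lactam
Product: 39 N-Boc 3'-acyl-1',5'-dihydropyrrol-2'-one macrocycle (C3'=C4'; C5'-H), via selenide 37 (not isolated), via selenoxide 38 (not isolated)
Conditions: PhSeCl, pyridine, CH2Cl2, 0 °C; then 30% H2O2, 0 °C to rt
Reagents that add atoms: none
Why: α-Selenenylation of the enolisable β-keto lactam at C3' and selenoxide syn-elimination toward the only β-hydrogens (C4'-H2) give the C3'=C4' alkene, selenium being oxidised far faster than the isolated alkenes, and the labile C3' centre disappears.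

Step 26
Reactants: 39 N-Boc pyrrolinone macrocycle
Product: 40 5'-deoxy target (N–H 3'-acyl-1',5'-dihydropyrrol-2'-one macrocycle)
Conditions: CF3CO2H/CH2Cl2 (1:4), 0 °C
Reagents that add atoms: none
Why: Acidolysis of the tert-butyl carbamate frees the lactam N–H under conditions short and cold enough for the vinyl group, the trisubstituted alkene and the aryl ether.

Step 27
Reactants: 40 5'-deoxy target
Product: 42 target CNP0151253.2, via hydroperoxide 41 (not isolated)
Conditions: O2 (1 atm), Et3N, MeCN, rt; then Me2S
Reagents that add atoms: dioxygen O=O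
Why: Base-mediated tautomerisation of the 3-acyl-1,5-dihydropyrrol-2-one to its electron-rich 2-hydroxypyrrole form, autoxidation at C5' (the known air oxidation of such acylpyrrolinones) and sulfide reduction of 41 install the hemiaminal hydroxyl without touching the alkenes, oxygen entering from the outer face left by H-5' because the benzylic carbon is held by the bridge, and ring–chain tautomerism lets any epimer drain to the more stable natural configuration.

Compound list
1 | 2,4,6-trimethylphenol | Cc1cc(C)c(O)c(C)c1 | starting material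
2 | 2,4,6-trimethylcyclohexan-1-ol (isomer mixture) | CC1CC(C)C(O)C(C)C1 | intermediate
3 | all-cis-2,4,6-trimethylcyclohexan-1-one (meso) | O=C1[C@H](C)C[C@H](C)C[C@@H]1C | intermediate
4 | lithium (4R,6S)-2,4,6-trimethylcyclohex-1-en-1-olate | [Li]OC1=C(C)C[C@H](C)C[C@@H]1C | intermediate
5 | (4R,6S)-2,4,6-trimethylcyclohex-1-en-1-yl triflate | O=S(=O)(OC1=C(C)C[C@H](C)C[C@@H]1C)C(F)(F)F | intermediate
6 | 3-methylbut-2-enal | CC(C)=CC=O | starting material
7 | (1E)-3-methylbuta-1,3-dien-1-yl acetate | CC(=C)/C=C/OC(C)=O | intermediate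
8 | 1,3-oxazolidin-2-one | O=C1NCCO1 | starting material
9 | ethyl (2E)-4-chloro-4-oxobut-2-enoate | CCOC(=O)/C=C/C(=O)Cl | starting material
10 | ethyl (2E)-4-oxo-4-(2-oxo-1,3-oxazolidin-3-yl)but-2-enoate | CCOC(=O)/C=C/C(=O)N1CCOC1=O | intermediate
11 | Diels–Alder adduct (1S,6R; acetoxy carbon as epimers) | CCOC(=O)[C@H]1CC(C)=CC(OC(C)=O)[C@@H]1C(=O)N1CCOC1=O | intermediate
12 | hydroxy ester (1S,6S) | CCOC(=O)[C@H]1CC(C)=CC(OC(C)=O)[C@@H]1CO | intermediate
13 | trans-fused lactol (3aS,7aS) | OC1OC[C@H]2C(O)C=C(C)C[C@H]12 | intermediate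
14 | (5R,6S)-5-ethenyl-6-(hydroxymethyl)-3-methylcyclohex-2-en-1-ol | C=C[C@H]1CC(C)=CC(O)[C@@H]1CO | intermediate
15 | allylic alcohol pivalate (1S,6R) | C=C[C@H]1CC(C)=CC(O)[C@@H]1COC(=O)C(C)(C)C | intermediate
16 | enone pivalate (1S,6R) | C=C[C@H]1CC(C)=CC(=O)[C@@H]1COC(=O)C(C)(C)C | intermediate
17 | dienyl triflate (1S,6S) | C=C[C@H]1C=C(C)C=C(OS(=O)(=O)C(F)(F)F)[C@@H]1COC(=O)C(C)(C)C | intermediate
18 | dienyl trimethylstannane (1S,6S) | C=C[C@H]1C=C(C)C=C([Sn](C)(C)C)[C@@H]1COC(=O)C(C)(C)C | intermediate
19 | cyclohexenyl cyclohexadienyl ketone (Nazarov precursor) | C=C[C@H]1C=C(C)C=C([C@@H]1COC(=O)C(C)(C)C)C(=O)C1=C(C)C[C@H](C)C[C@@H]1C | intermediate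
20 | difluoroboron C8a=C9 enolate | C=C[C@H]1C=C(C)[C@@H]2[C@H]([C@@H]1COC(=O)C(C)(C)C)C(OB(F)F)=C1[C@@H](C)C[C@@H](C)C[C@]12C | intermediate
21 | tricyclic ketone pivalate (Nazarov product) | C=C[C@H]1C=C(C)[C@@H]2[C@H]([C@@H]1COC(=O)C(C)(C)C)C(=O)[C@@H]1[C@@H](C)C[C@@H](C)C[C@]12C | intermediate
22 | 9α-hydroxy pivalate | C=C[C@H]1C=C(C)[C@@H]2[C@H]([C@@H]1COC(=O)C(C)(C)C)[C@H](O)[C@@H]1[C@@H](C)C[C@@H](C)C[C@]12C | intermediate
23 | tricyclic diol | C=C[C@H]1C=C(C)[C@@H]2[C@H]([C@@H]1CO)[C@H](O)[C@@H]1[C@@H](C)C[C@@H](C)C[C@]12C | intermediate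
24 | bis(triethylsilyl) ether | C=C[C@H]1C=C(C)[C@@H]2[C@H]([C@@H]1CO[Si](CC)(CC)CC)[C@H](O[Si](CC)(CC)CC)[C@@H]1[C@@H](C)C[C@@H](C)C[C@]12C | intermediate
25 | alkoxysulfonium chloride | C=C[C@H]1C=C(C)[C@@H]2[C@H]([C@@H]1CO[S+](C)C)[C@H](O[Si](CC)(CC)CC)[C@@H]1[C@@H](C)C[C@@H](C)C[C@]12C.[Cl-] | intermediate
26 | 9α-silyloxy aldehyde | C=C[C@H]1C=C(C)[C@@H]2[C@H]([C@@H]1C=O)[C@H](O[Si](CC)(CC)CC)[C@@H]1[C@@H](C)C[C@@H](C)C[C@]12C | intermediate
27 | N-Boc-4-iodo-L-phenylalanine | CC(C)(C)OC(=O)N[C@@H](Cc1ccc(I)cc1)C(=O)O | starting material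
28 | Meldrum's acid | CC1(C)OC(=O)CC(=O)O1 | starting material
29 | acyl Meldrum's acid | CC(C)(C)OC(=O)N[C@@H](Cc1ccc(I)cc1)C(=O)C1C(=O)OC(C)(C)OC1=O | intermediate
30 | alkyl Meldrum's acid | CC(C)(C)OC(=O)N[C@@H](Cc1ccc(I)cc1)CC1C(=O)OC(C)(C)OC1=O | intermediate
31 | tert-butyl (2R)-2-(4-iodobenzyl)-5-oxopyrrolidine-1-carboxylate | CC(C)(C)OC(=O)N1C(=O)CC[C@@H]1Cc1ccc(I)cc1 | intermediate
32 | lactam lithium enolate | CC(C)(C)OC(=O)N1C(O[Li])=CC[C@@H]1Cc1ccc(I)cc1 | intermediate
33 | aldol adduct | C=C[C@H]1C=C(C)[C@@H]2[C@H]([C@@H]1C(O)C1C[C@H](Cc3ccc(I)cc3)N(C(=O)OC(C)(C)C)C1=O)[C@H](O[Si](CC)(CC)CC)[C@@H]1[C@@H](C)C[C@@H](C)C[C@]12C | intermediate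
34 | silyl-protected β-keto lactam | C=C[C@H]1C=C(C)[C@@H]2[C@H]([C@@H]1C(=O)C1C[C@H](Cc3ccc(I)cc3)N(C(=O)OC(C)(C)C)C1=O)[C@H](O[Si](CC)(CC)CC)[C@@H]1[C@@H](C)C[C@@H](C)C[C@]12C | intermediate
35 | 9α-hydroxy β-keto lactam | C=C[C@H]1C=C(C)[C@@H]2[C@H]([C@@H]1C(=O)C1C[C@H](Cc3ccc(I)cc3)N(C(=O)OC(C)(C)C)C1=O)[C@H](O)[C@@H]1[C@@H](C)C[C@@H](C)C[C@]12C | intermediate
36 | N-Boc macrocyclic β-keto lactam | C=C[C@H]1C=C(C)[C@@H]2[C@H]3[C@H](Oc4ccc(cc4)C[C@H]4CC(C(=O)N4C(=O)OC(C)(C)C)C(=O)[C@H]13)[C@@H]1[C@@H](C)C[C@@H](C)C[C@]12C | intermediate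
37 | 3'-phenylselanyl macrocycle | C=C[C@H]1C=C(C)[C@@H]2[C@H]3[C@H](Oc4ccc(cc4)C[C@H]4CC([Se]c5ccccc5)(C(=O)N4C(=O)OC(C)(C)C)C(=O)[C@H]13)[C@@H]1[C@@H](C)C[C@@H](C)C[C@]12C | intermediate
38 | selenoxide | C=C[C@H]1C=C(C)[C@@H]2[C@H]3[C@H](Oc4ccc(cc4)C[C@H]4CC([Se](=O)c5ccccc5)(C(=O)N4C(=O)OC(C)(C)C)C(=O)[C@H]13)[C@@H]1[C@@H](C)C[C@@H](C)C[C@]12C | intermediate
39 | N-Boc acylpyrrolinone macrocycle | C=C[C@H]1C=C(C)[C@@H]2[C@H]3[C@H](Oc4ccc(cc4)C[C@H]4C=C(C(=O)N4C(=O)OC(C)(C)C)C(=O)[C@H]13)[C@@H]1[C@@H](C)C[C@@H](C)C[C@]12C | intermediate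
40 | 5'-deoxy target | C=C[C@H]1C=C(C)[C@@H]2[C@H]3[C@H](Oc4ccc(cc4)C[C@H]4C=C(C(=O)N4)C(=O)[C@H]13)[C@@H]1[C@@H](C)C[C@@H](C)C[C@]12C | intermediate
41 | 5'-hydroperoxide | C=C[C@H]1C=C(C)[C@@H]2[C@H]3[C@H](Oc4ccc(cc4)C[C@@]4(OO)C=C(C(=O)N4)C(=O)[C@H]13)[C@@H]1[C@@H](C)C[C@@H](C)C[C@]12C | intermediate
42 | CNP0151253.2 | C=C[C@H]1C=C(C)[C@@H]2[C@H]3[C@H](Oc4ccc(cc4)C[C@@]4(O)C=C(C(=O)N4)C(=O)[C@H]13)[C@@H]1[C@@H](C)C[C@@H](C)C[C@]12C | target

Total step count: 27. Longest linear sequence: 21 steps (steps 4, 6–18 and 21–27, from 3-methylbut-2-enal).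

Steps most likely to fail

Step 15.
- What may go wrong: the silane may reduce the Lewis-acid-activated trienone before ring closure. Acid may drive the skipped vinyl/diene unit of ring C toward an aromatic ring. The pivalate carbonyl may intercept the oxyallyl cation. Hydride or proton may reach the wrong terminus or face.
- Fallback (from 19, rejoining at 23): hydride delivery is made intramolecular and the ester is removed. i-Bu2AlH (CH2Cl2, −78 °C) reduces the ketone and cleaves the pivalate to the dienediol F1. MnO2 re-oxidises only the bis-allylic alcohol to the hydroxy dienone F2. i-Pr2SiHCl/imidazole then gives the diisopropylsilyl ether F3.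
- BF3·OEt2 without external silane triggers the same 4π closure. The Si–H bond, tethered to the β-oriented C1 arm, is then held over the β face of C9a in a six-membered transition state. Silicon passes to the enolate oxygen to give the cyclic silyl enol ether F4.
- The model for this delivery is the Lewis-acid-promoted intramolecular hydrosilylation of carbonyl groups by alkoxyhydrosilanes. Cold HF·pyridine releases the hydroxy ketone F5, and LiAlH4 as in step 16 rejoins the route at 23.

Step 24.
- What may go wrong: closure of the strained ring may be so slow that intermolecular coupling, loss of iodine by reduction, or base- and heat-induced loss of the Boc group takes over.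
- Fallback (from 34, rejoining at 36): the arene is changed from electrophile to nucleophile and the ring is closed oxidatively at room temperature. Miyaura borylation of 34 (B2pin2, PdCl2(dppf), KOAc, dioxane, 80 °C) gives the pinacol boronate F6.
- KHF2 in aqueous MeOH converts F6 into the potassium trifluoroborate F7 and removes the silyl ether at the same time. Chan–Lam-type etherification (Cu(OAc)2, DMAP, 4 Å MS, O2, CH2Cl2, high dilution) then forms the C9–O–aryl bond and rejoins the route at 36.

Step 27.
- What may go wrong: tautomerisation inside the strained ring may be sluggish, and the radical chain may attack the doubly allylic C2–H or over-oxidise the product.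
- Fallback (from 40, rejoining at 42): the autoxidation is replaced by an ionic halogenation/solvolysis sequence. i-Pr3SiOTf/Et3N traps 40 as the 2-silyloxypyrrole F8. NBS at −78 °C, which is far faster on this ring than on the alkenes, gives the 5'-bromo lactam F9. Aqueous NaHCO3 hydrolyses F9 through the N-acyliminium ion to 42.

Further compounds
F1 | step 15 | dienediol (carbinol epimers) | C=C[C@H]1C=C(C)C=C([C@@H]1CO)C(O)C1=C(C)C[C@H](C)C[C@@H]1C
F2 | step 15 | hydroxy dienone | C=C[C@H]1C=C(C)C=C([C@@H]1CO)C(=O)C1=C(C)C[C@H](C)C[C@@H]1C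
F3 | step 15 | diisopropylsilyl ether of F2 | C=C[C@H]1C=C(C)C=C([C@@H]1CO[SiH](C(C)C)C(C)C)C(=O)C1=C(C)C[C@H](C)C[C@@H]1C
F4 | step 15 | cyclic silyl enol ether | C=C[C@H]1C=C(C)[C@@H]2[C@@H]3[C@@H]1CO[Si](C(C)C)(C(C)C)OC3=C1[C@@H](C)C[C@@H](C)C[C@]12C
F5 | step 15 | tricyclic hydroxy ketone | C=C[C@H]1C=C(C)[C@@H]2[C@H]([C@@H]1CO)C(=O)[C@@H]1[C@@H](C)C[C@@H](C)C[C@]12C
F6 | step 24 | aryl pinacol boronate of 34 | C=C[C@H]1C=C(C)[C@@H]2[C@H]([C@@H]1C(=O)C1C[C@H](Cc3ccc(cc3)B3OC(C)(C)C(C)(C)O3)N(C(=O)OC(C)(C)C)C1=O)[C@H](O[Si](CC)(CC)CC)[C@@H]1[C@@H](C)C[C@@H](C)C[C@]12C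
F7 | step 24 | potassium aryltrifluoroborate with free 9α-OH | [K+].C=C[C@H]1C=C(C)[C@@H]2[C@H]([C@@H]1C(=O)C1C[C@H](Cc3ccc(cc3)[B-](F)(F)F)N(C(=O)OC(C)(C)C)C1=O)[C@H](O)[C@@H]1[C@@H](C)C[C@@H](C)C[C@]12C
F8 | step 27 | 2-(triisopropylsilyloxy)pyrrole macrocycle | C=C[C@H]1C=C(C)[C@@H]2[C@H]3[C@H](Oc4ccc(cc4)Cc4cc(c(O[Si](C(C)C)(C(C)C)C(C)C)[nH]4)C(=O)[C@H]13)[C@@H]1[C@@H](C)C[C@@H](C)C[C@]12C
F9 | step 27 | 5'-bromo lactam macrocycle (C5' undefined) | C=C[C@H]1C=C(C)[C@@H]2[C@H]3[C@H](Oc4ccc(cc4)CC4(Br)C=C(C(=O)N4)C(=O)[C@H]13)[C@@H]1[C@@H](C)C[C@@H](C)C[C@]12C
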